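## Retrosynthetic overview

1. Target ⇒ Wittig isopropylidenation and crotyl→prenyl cross-metathesis ⇒ a trione acid carrying an (E)-crotyl group on C6 ⇒ key step: dearomative [3,3] Claisen shift of a 5-O-[(R)-but-3-en-2-yl] aryl ether, whose 1,3-chirality transfer sets the quaternary carbon.
2. That ether ⇒ rhodium-catalysed allylic etherification and Negishi coupling of a 6-iodo tricyclic lactone with an alkylzinc made from diethyl (S)-malate (Seebach alkylation sets the side-chain centre).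
3. Iodo-lactone ⇒ aromatic Claisen shift of a 7-O-[(S)-4-phenylbut-3-en-2-yl] ether to C8 (chirality transfer sets the benzylic centre), then cross-metathesis and oxidation.
4. cis-2,3-Dimethylchromanone ⇒ phloroglucinol and tert-butyl (S)-3-hydroxybutanoate (Fráter–Seebach methylation, Mitsunobu inversion, Friedel–Crafts closure).
5. Rings: the carbocycle is bought as phloroglucinol; the pyranone ring is closed first; a temporary δ-lactone ring is closed next and opened again right after the key step.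

Assumption: tert-butyl (S)-3-hydroxybutanoate, diethyl (S)-malate and (R)-but-3-en-2-ol are taken as inexpensive commercial enantiopure materials, and the enolised triones are drawn in the tautomer of the target SMILES.

## Route

Step 1
Reactants: 1 tert-butyl (3S)-3-hydroxybutanoate
Product: 2 tert-butyl (2S,3S)-3-hydroxy-2-methylbutanoate
Conditions: LiN(i-Pr)2 (2.2 equiv), THF, −78 to −20 °C; MeI, −78 to 0 °C
Reagents that add atoms: iodomethane, IC
Why: Fráter–Seebach alkylation, in which the chelated lithium alkoxide–enolate dianion is methylated anti to the C3 methyl group, so the bought C3 centre sets C2 (2S,3S, about 95:5).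

Step 2
Reactants: 2 tert-butyl (2S,3S)-3-hydroxy-2-methylbutanoate; 3 benzene-1,3,5-triol (phloroglucinol)
Product: 4 tert-butyl (2S,3R)-3-(3,5-dihydroxyphenoxy)-2-methylbutanoate
Conditions: PPh3, DIAD, 3 (3 equiv), THF, 0 °C to rt
Reagents that add atoms: none
Why: Mitsunobu etherification, in which the acidic phenol displaces the activated secondary alcohol by SN2 with inversion (3S to 3R) while the excess triol limits double etherification.

Step 3
Reactants: 4 tert-butyl (2S,3R)-3-(3,5-dihydroxyphenoxy)-2-methylbutanoate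
Product: 6 (2R,3S)-5,7-dihydroxy-2,3-dimethylchroman-4-one, via free acid 5 (not isolated)
Conditions: TFA, anisole, CH2Cl2, 0 °C to rt; then (CF3CO)2O, 0 °C to rt; MeOH quench
Reagents that add atoms: none
Why: Acidolysis of the tert-butyl ester followed by intramolecular Friedel–Crafts acylation through the mixed trifluoroacetic anhydride closes the pyranone ring at either of the two equivalent ortho carbons without touching the stereocentres, so the inverted ether carbon gives the cis-2,3-dimethylchromanone.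

Step 4
Reactants: 7 (2R)-but-3-en-2-ol; 8 styrene
Product: 9 (2R,3E)-4-phenylbut-3-en-2-ol
Conditions: second-generation Grubbs catalyst RuCl2(=CHPh)(H2IMes)(PCy3) (2 mol %), 8 (3 equiv), CH2Cl2, 40 °C
Reagents that add atoms: none
Why: Olefin cross-metathesis of a secondary allylic alcohol with excess styrene gives the E-disubstituted alkene and does not involve the carbinol stereocentre.

Step 5
Reactants: 6 (2R,3S)-5,7-dihydroxy-2,3-dimethylchroman-4-one; 9 (2R,3E)-4-phenylbut-3-en-2-ol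
Product: 10 (2R,3S)-5-hydroxy-2,3-dimethyl-7-{[(2S,3E)-4-phenylbut-3-en-2-yl]oxy}chroman-4-one
Conditions: PPh3, DIAD, PhMe–THF, −20 to 0 °C
Reagents that add atoms: none
Why: Mitsunobu reaction, in which only the non-chelated and more acidic 7-OH reacts and the allylic carbinol is inverted (R to S) by SN2.

Step 6
Reactants: 10 (2R,3S)-5-hydroxy-2,3-dimethyl-7-{[(2S,3E)-4-phenylbut-3-en-2-yl]oxy}chroman-4-one
Product: 11 (2R,3S)-5-hydroxy-6-iodo-2,3-dimethyl-7-{[(2S,3E)-4-phenylbut-3-en-2-yl]oxy}chroman-4-one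
Conditions: BnMe3N ICl2 (1.05 equiv), CaCO3, CH2Cl2–MeOH, 0 °C to rt
Reagents that add atoms: benzyltrimethylammonium dichloroiodate, C[N+](C)(C)Cc1ccccc1.Cl[I-]Cl
Why: Electrophilic aromatic iodination ortho to the only free phenol puts iodine on C6, where it blocks that carbon in the next step and later serves as the coupling handle.

Step 7
Reactants: 11 (2R,3S)-5-hydroxy-6-iodo-2,3-dimethyl-7-{[(2S,3E)-4-phenylbut-3-en-2-yl]oxy}chroman-4-one
Product: 12 (2R,3S)-5,7-dihydroxy-6-iodo-2,3-dimethyl-8-[(1S,2E)-1-phenylbut-2-en-1-yl]chroman-4-one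
Conditions: Eu(fod)3 (10 mol %), CHCl3, 60 °C
Reagents that add atoms: none
Why: Aromatic Claisen rearrangement ([3,3]) to the only free ortho carbon C8 followed by enolisation, in which suprafacial allyl transposition with the methyl group pseudo-equatorial transfers the ether stereocentre to the new benzylic carbon (1S) and leaves an (E)-propenyl group.

Step 8
Reactants: 12 (2R,3S)-5,7-dihydroxy-6-iodo-2,3-dimethyl-8-[(1S,2E)-1-phenylbut-2-en-1-yl]chroman-4-one
Product: 13 (2R,3S)-5,7-dihydroxy-6-iodo-2,3-dimethyl-8-[(1S,2E)-1-phenyl-3-(4,4,5,5-tetramethyl-1,3,2-dioxaborolan-2-yl)prop-2-en-1-yl]chroman-4-one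
Conditions: vinylboronic acid pinacol ester (5 equiv), second-generation Hoveyda–Grubbs catalyst RuCl2(=CH-C6H4-2-O-i-Pr)(H2IMes) (10 mol %), 1,4-benzoquinone (20 mol %), CH2Cl2, 40 °C
Reagents that add atoms: 4,4,5,5-tetramethyl-2-vinyl-1,3,2-dioxaborolane, C=CB1OC(C)(C)C(C)(C)O1
Why: Olefin cross-metathesis exchanges the ethylidene terminus for an (E)-borylmethylidene, which puts boron on the carbon that must become the carboxyl carbon, while benzoquinone suppresses alkene migration toward the benzylic centre.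

Step 9
Reactants: 13 (2R,3S)-5,7-dihydroxy-6-iodo-2,3-dimethyl-8-[(1S,2E)-1-phenyl-3-(4,4,5,5-tetramethyl-1,3,2-dioxaborolan-2-yl)prop-2-en-1-yl]chroman-4-one
Product: 15 (2R,3S,10S)-5,8-dihydroxy-6-iodo-2,3-dimethyl-10-phenyl-2,3,9,10-tetrahydro-4H,8H-pyrano[2,3-f]chromen-4-one, via hydroxy aldehyde 14 (not isolated)
Conditions: 30 % H2O2, pH 7 phosphate buffer, THF, 0 °C to rt
Reagents that add atoms: hydrogen peroxide, OO
Why: Oxidation of the alkenyl C–B bond by 1,2-boronate migration gives the enol and hence the aldehyde, which the neighbouring 7-OH traps as the six-ring lactol.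

Step 10
Reactants: 15 (2R,3S,10S)-5,8-dihydroxy-6-iodo-2,3-dimethyl-10-phenyl-2,3,9,10-tetrahydro-4H,8H-pyrano[2,3-f]chromen-4-one
Product: 16 (2R,3S,10S)-5-hydroxy-6-iodo-2,3-dimethyl-10-phenyl-2,3,9,10-tetrahydro-4H,8H-pyrano[2,3-f]chromene-4,8-dione
Conditions: Ag2CO3 on Celite (5 equiv), PhMe, 90 °C
Reagents that add atoms: none
Why: Fétizon oxidation turns the lactol into the δ-lactone under neutral conditions, masking the acid and the 7-OH together and leaving the 5-OH as the only free phenol.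

Step 11
Reactants: 17 diethyl (2S)-2-hydroxybutanedioate (diethyl L-malate); 18 4-bromo-2-methylbut-1-ene
Product: 19 diethyl (2S,3R)-2-hydroxy-3-(3-methylbut-3-en-1-yl)butanedioate
Conditions: LiN(SiMe3)2 (2.1 equiv), THF, −78 to −20 °C; 18 (3 equiv), DMPU, −78 to 0 °C
Reagents that add atoms: none
Why: Seebach alkylation of the malate alkoxide–enolate dianion occurs anti to the ester-bearing carbinol substituent, so the bought C2 centre sets C3 (2S,3R).

Step 12
Reactants: 19 diethyl (2S,3R)-2-hydroxy-3-(3-methylbut-3-en-1-yl)butanedioate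
Product: 20 (2S,3S)-3-(hydroxymethyl)-6-methylhept-6-ene-1,2-diol
Conditions: LiAlH4, THF, 0 °C to reflux; aqueous work-up
Reagents that add atoms: none
Why: Hydride reduction of both esters gives the triol without affecting either stereocentre.

Step 13
Reactants: 20 (2S,3S)-3-(hydroxymethyl)-6-methylhept-6-ene-1,2-diol
Product: 21 (2S)-2-[(4S)-2,2-dimethyl-1,3-dioxolan-4-yl]-5-methylhex-5-en-1-ol
Conditions: Me2C(OMe)2, p-TsOH·H2O (2 mol %), acetone, rt
Reagents that add atoms: 2,2-dimethoxypropane, COC(C)(C)OC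
Why: Thermodynamic acetalisation selects the five-membered dioxolane of the terminal 1,2-diol over the 1,3-dioxane and leaves the other primary alcohol free.

Step 14
Reactants: 21 (2S)-2-[(4S)-2,2-dimethyl-1,3-dioxolan-4-yl]-5-methylhex-5-en-1-ol
Product: 22 (4S)-4-[(2R)-1-iodo-5-methylhex-5-en-2-yl]-2,2-dimethyl-1,3-dioxolane
Conditions: iodine, PPh3, imidazole, CH2Cl2, 0 °C to rt
Reagents that add atoms: iodine, [I][I]
Why: Appel iodination converts the primary alcohol into the iodide by SN2 at the CH2 group, leaving the adjacent stereocentre untouched.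

Step 15
Reactants: 16 (2R,3S,10S)-5-hydroxy-6-iodo-2,3-dimethyl-10-phenyl-2,3,9,10-tetrahydro-4H,8H-pyrano[2,3-f]chromene-4,8-dione; 22 (4S)-4-[(2R)-1-iodo-5-methylhex-5-en-2-yl]-2,2-dimethyl-1,3-dioxolane
Product: 24 (2R,3S,10S)-6-{(2S)-2-[(4S)-2,2-dimethyl-1,3-dioxolan-4-yl]-5-methylhex-5-en-1-yl}-5-hydroxy-2,3-dimethyl-10-phenyl-2,3,9,10-tetrahydro-4H,8H-pyrano[2,3-f]chromene-4,8-dione, via alkylzinc iodide 23 (not isolated)
Conditions: 22, Zn dust, LiCl, THF, 40 °C; 16, NaH (1.0 equiv), THF, 0 °C; then Pd(OAc)2 (5 mol %), SPhos (10 mol %), THF–NMP, 50 °C; 1 M HCl work-up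
Reagents that add atoms: none
Why: Negishi sp2–sp3 cross-coupling, in which zinc insertion gives a primary alkylzinc whose β-stereocentre is not involved and which couples with the hindered aryl iodide (phenol masked as its sodium salt) under a bulky biarylphosphine–palladium catalyst that tolerates lactone, ketone and acetal.

Step 16
Reactants: 7 (2R)-but-3-en-2-ol
Product: 25 (2R)-but-3-en-2-yl methyl carbonate
Conditions: ClCO2Me, pyridine, CH2Cl2, 0 °C
Reagents that add atoms: methyl chloroformate, COC(=O)Cl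
Why: O-Acylation of the alcohol gives the allylic carbonate with retention, because the C–O bond of the stereocentre is not broken.

Step 17
Reactants: 24 (2R,3S,10S)-6-{(2S)-2-[(4S)-2,2-dimethyl-1,3-dioxolan-4-yl]-5-methylhex-5-en-1-yl}-5-hydroxy-2,3-dimethyl-10-phenyl-2,3,9,10-tetrahydro-4H,8H-pyrano[2,3-f]chromene-4,8-dione; 25 (2R)-but-3-en-2-yl methyl carbonate
Product: 26 (2R,3S,10S)-5-{[(2R)-but-3-en-2-yl]oxy}-6-{(2S)-2-[(4S)-2,2-dimethyl-1,3-dioxolan-4-yl]-5-methylhex-5-en-1-yl}-2,3-dimethyl-10-phenyl-2,3,9,10-tetrahydro-4H,8H-pyrano[2,3-f]chromene-4,8-dione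
Conditions: 25 (1.5 equiv), RhCl(PPh3)3 (10 mol %), P(OMe)3 (40 mol %), THF, 30 °C
Reagents that add atoms: none
Why: Rhodium-catalysed allylic etherification, in which ionisation of the branched carbonate and attack of the phenoxide (formed in situ by the released methoxide) each proceed with inversion, so the ether forms at the secondary carbon with net retention (R) under base-free conditions that spare the lactone.

Step 18
Reactants: 26 (2R,3S,10S)-5-{[(2R)-but-3-en-2-yl]oxy}-6-{(2S)-2-[(4S)-2,2-dimethyl-1,3-dioxolan-4-yl]-5-methylhex-5-en-1-yl}-2,3-dimethyl-10-phenyl-2,3,9,10-tetrahydro-4H,8H-pyrano[2,3-f]chromene-4,8-dione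
Product: 28 (3S)-3-[(2R,3S,6R)-6-[(2E)-but-2-en-1-yl]-6-{(2S)-2-[(4S)-2,2-dimethyl-1,3-dioxolan-4-yl]-5-methylhex-5-en-1-yl}-4-hydroxy-2,3-dimethyl-5,7-dioxo-3,5,6,7-tetrahydro-2H-chromen-8-yl]-3-phenylpropanoic acid, via dienone lactone 27 (not isolated)
Conditions: PhMe, 110 °C; then THF–H2O, DMAP (10 mol %), rt
Reagents that add atoms: water, O
Why: Dearomative aromatic Claisen rearrangement ([3,3]) onto the alkyl-bearing ortho carbon C6 through a chair transition state with the carbinol methyl pseudo-equatorial, so the bought (R)-centre dictates which face of C6 is attacked and the (E)-crotyl geometry (6R here, the same arrangement that is 6S in the target), after which water opens the activated enol lactone to the acid and the stabilised trione.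

Step 19
Reactants: 28 (3S)-3-[(2R,3S,6R)-6-[(2E)-but-2-en-1-yl]-6-{(2S)-2-[(4S)-2,2-dimethyl-1,3-dioxolan-4-yl]-5-methylhex-5-en-1-yl}-4-hydroxy-2,3-dimethyl-5,7-dioxo-3,5,6,7-tetrahydro-2H-chromen-8-yl]-3-phenylpropanoic acid
Product: 29 (3S)-3-[(2R,3S,6R)-6-{(2S)-2-[(4S)-2,2-dimethyl-1,3-dioxolan-4-yl]-5-methylhex-5-en-1-yl}-4-hydroxy-2,3-dimethyl-6-(3-methylbut-2-en-1-yl)-5,7-dioxo-3,5,6,7-tetrahydro-2H-chromen-8-yl]-3-phenylpropanoic acid
Conditions: 2-methylbut-2-ene–CH2Cl2 (1:1), second-generation Hoveyda–Grubbs catalyst RuCl2(=CH-C6H4-2-O-i-Pr)(H2IMes) (10 mol %), 40 °C, sealed tube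
Reagents that add atoms: 2-methylbut-2-ene, CC=C(C)C
Why: Olefin cross-metathesis swaps the ethylidene terminus of the crotyl group for isopropylidene, the 1,1-disubstituted alkene being inert and no partner for a six-ring ring-closing metathesis being present yet.

Step 20
Reactants: 29 (3S)-3-[(2R,3S,6R)-6-{(2S)-2-[(4S)-2,2-dimethyl-1,3-dioxolan-4-yl]-5-methylhex-5-en-1-yl}-4-hydroxy-2,3-dimethyl-6-(3-methylbut-2-en-1-yl)-5,7-dioxo-3,5,6,7-tetrahydro-2H-chromen-8-yl]-3-phenylpropanoic acid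
Product: 30 (3S)-3-[(2R,3S,6R)-6-[(2S)-2-formyl-5-methylhex-5-en-1-yl]-4-hydroxy-2,3-dimethyl-6-(3-methylbut-2-en-1-yl)-5,7-dioxo-3,5,6,7-tetrahydro-2H-chromen-8-yl]-3-phenylpropanoic acid
Conditions: H5IO6 (2.2 equiv), EtOAc, 0 °C to rt
Reagents that add atoms: none
Why: Periodic acid hydrolyses the terminal acetonide and cleaves the resulting 1,2-diol (Malaprade glycol cleavage) to the aldehyde under mild conditions that do not epimerise the adjacent stereocentre.

Step 21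
Reactants: 30 (3S)-3-[(2R,3S,6R)-6-[(2S)-2-formyl-5-methylhex-5-en-1-yl]-4-hydroxy-2,3-dimethyl-6-(3-methylbut-2-en-1-yl)-5,7-dioxo-3,5,6,7-tetrahydro-2H-chromen-8-yl]-3-phenylpropanoic acid
Product: 31 (3S)-3-[(2R,3S,6S)-4-hydroxy-2,3-dimethyl-6-(3-methylbut-2-en-1-yl)-6-[(2S)-5-methyl-2-(2-methylprop-1-en-1-yl)hex-5-en-1-yl]-5,7-dioxo-3,5,6,7-tetrahydro-2H-chromen-8-yl]-3-phenylpropanoic acid
Conditions: i-PrPPh3 iodide (5 equiv), n-BuLi (5 equiv), THF, 0 °C; add 30 at −78 °C, then to 0 °C; pH 4 work-up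
Reagents that add atoms: isopropyltriphenylphosphonium iodide, CC(C)[P+](c1ccccc1)(c1ccccc1)c1ccccc1.[I-]
Why: Wittig olefination with the non-stabilised isopropylidene ylide turns the aldehyde into the 2-methylprop-1-enyl group, the excess ylide first deprotonating the acid and the enol so that the trione anion shields the cis-chromanone C3–H from epimerisation.

## Compound list

1 | tert-butyl (3S)-3-hydroxybutanoate | C[C@H](O)CC(=O)OC(C)(C)C | starting material
2 | tert-butyl (2S,3S)-3-hydroxy-2-methylbutanoate | C[C@H](O)[C@H](C)C(=O)OC(C)(C)C | intermediate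
3 | benzene-1,3,5-triol (phloroglucinol) | Oc1cc(O)cc(O)c1 | starting material
4 | tert-butyl (2S,3R)-3-(3,5-dihydroxyphenoxy)-2-methylbutanoate | C[C@@H](Oc1cc(O)cc(O)c1)[C@H](C)C(=O)OC(C)(C)C | intermediate
5 | (2S,3R)-3-(3,5-dihydroxyphenoxy)-2-methylbutanoic acid (not isolated) | C[C@@H](Oc1cc(O)cc(O)c1)[C@H](C)C(=O)O | intermediate
6 | (2R,3S)-5,7-dihydroxy-2,3-dimethylchroman-4-one (cis) | C[C@H]1Oc2cc(O)cc(O)c2C(=O)[C@H]1C | intermediate
7 | (2R)-but-3-en-2-ol | C[C@@H](O)C=C | starting material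
8 | styrene | C=Cc1ccccc1 | starting material
9 | (2R,3E)-4-phenylbut-3-en-2-ol | C[C@@H](O)/C=C/c1ccccc1 | intermediate
10 | (2R,3S)-5-hydroxy-2,3-dimethyl-7-{[(2S,3E)-4-phenylbut-3-en-2-yl]oxy}chroman-4-one | C[C@H]1Oc2cc(O[C@@H](C)/C=C/c3ccccc3)cc(O)c2C(=O)[C@H]1C | intermediate
11 | (2R,3S)-5-hydroxy-6-iodo-2,3-dimethyl-7-{[(2S,3E)-4-phenylbut-3-en-2-yl]oxy}chroman-4-one | C[C@H]1Oc2cc(O[C@@H](C)/C=C/c3ccccc3)c(I)c(O)c2C(=O)[C@H]1C | intermediate
12 | (2R,3S)-5,7-dihydroxy-6-iodo-2,3-dimethyl-8-[(1S,2E)-1-phenylbut-2-en-1-yl]chroman-4-one | C[C@H]1Oc2c([C@@H](/C=C/C)c3ccccc3)c(O)c(I)c(O)c2C(=O)[C@H]1C | intermediate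
13 | (2R,3S)-5,7-dihydroxy-6-iodo-2,3-dimethyl-8-[(1S,2E)-1-phenyl-3-(4,4,5,5-tetramethyl-1,3,2-dioxaborolan-2-yl)prop-2-en-1-yl]chroman-4-one | C[C@H]1Oc2c([C@@H](/C=C/B3OC(C)(C)C(C)(C)O3)c3ccccc3)c(O)c(I)c(O)c2C(=O)[C@H]1C | intermediate
14 | (3S)-3-[(2R,3S)-5,7-dihydroxy-6-iodo-2,3-dimethyl-4-oxochroman-8-yl]-3-phenylpropanal (not isolated) | C[C@H]1Oc2c([C@@H](CC=O)c3ccccc3)c(O)c(I)c(O)c2C(=O)[C@H]1C | intermediate
15 | (2R,3S,10S)-5,8-dihydroxy-6-iodo-2,3-dimethyl-10-phenyl-2,3,9,10-tetrahydro-4H,8H-pyrano[2,3-f]chromen-4-one (six-ring lactol on the 7-oxygen, both C8 epimers) | C[C@H]1Oc2c3c(OC(O)C[C@H]3c3ccccc3)c(I)c(O)c2C(=O)[C@H]1C | intermediate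
16 | (2R,3S,10S)-5-hydroxy-6-iodo-2,3-dimethyl-10-phenyl-2,3,9,10-tetrahydro-4H,8H-pyrano[2,3-f]chromene-4,8-dione (δ-lactone) | C[C@H]1Oc2c3c(OC(=O)C[C@H]3c3ccccc3)c(I)c(O)c2C(=O)[C@H]1C | intermediate
17 | diethyl (2S)-2-hydroxybutanedioate (diethyl L-malate) | CCOC(=O)C[C@H](O)C(=O)OCC | starting material
18 | 4-bromo-2-methylbut-1-ene | C=C(C)CCBr | starting material
19 | diethyl (2S,3R)-2-hydroxy-3-(3-methylbut-3-en-1-yl)butanedioate | CCOC(=O)[C@H](CCC(C)=C)[C@H](O)C(=O)OCC | intermediate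
20 | (2S,3S)-3-(hydroxymethyl)-6-methylhept-6-ene-1,2-diol | OC[C@H](CCC(C)=C)[C@H](O)CO | intermediate
21 | (2S)-2-[(4S)-2,2-dimethyl-1,3-dioxolan-4-yl]-5-methylhex-5-en-1-ol | OC[C@H](CCC(C)=C)[C@H]1COC(C)(C)O1 | intermediate
22 | (4S)-4-[(2R)-1-iodo-5-methylhex-5-en-2-yl]-2,2-dimethyl-1,3-dioxolane | IC[C@H](CCC(C)=C)[C@H]1COC(C)(C)O1 | intermediate
23 | {(2R)-2-[(4S)-2,2-dimethyl-1,3-dioxolan-4-yl]-5-methylhex-5-en-1-yl}zinc iodide (not isolated) | I[Zn]C[C@H](CCC(C)=C)[C@H]1COC(C)(C)O1 | intermediate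
24 | (2R,3S,10S)-6-{(2S)-2-[(4S)-2,2-dimethyl-1,3-dioxolan-4-yl]-5-methylhex-5-en-1-yl}-5-hydroxy-2,3-dimethyl-10-phenyl-2,3,9,10-tetrahydro-4H,8H-pyrano[2,3-f]chromene-4,8-dione | C[C@H]1Oc2c3c(OC(=O)C[C@H]3c3ccccc3)c(C[C@H](CCC(C)=C)[C@H]3COC(C)(C)O3)c(O)c2C(=O)[C@H]1C | intermediate
25 | (2R)-but-3-en-2-yl methyl carbonate | COC(=O)O[C@H](C)C=C | intermediate
26 | (2R,3S,10S)-5-{[(2R)-but-3-en-2-yl]oxy}-6-{(2S)-2-[(4S)-2,2-dimethyl-1,3-dioxolan-4-yl]-5-methylhex-5-en-1-yl}-2,3-dimethyl-10-phenyl-2,3,9,10-tetrahydro-4H,8H-pyrano[2,3-f]chromene-4,8-dione | C[C@H]1Oc2c3c(OC(=O)C[C@H]3c3ccccc3)c(C[C@H](CCC(C)=C)[C@H]3COC(C)(C)O3)c(O[C@H](C)C=C)c2C(=O)[C@H]1C | intermediate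
27 | (2R,3S,6R,10S)-6-[(2E)-but-2-en-1-yl]-6-{(2S)-2-[(4S)-2,2-dimethyl-1,3-dioxolan-4-yl]-5-methylhex-5-en-1-yl}-2,3-dimethyl-10-phenyl-2,3,9,10-tetrahydro-4H-pyrano[2,3-f]chromene-4,5,8(6H)-trione (not isolated) | C[C@H]1OC2=C(C(=O)[C@H]1C)C(=O)[C@](C/C=C/C)(C[C@H](CCC(C)=C)[C@H]1COC(C)(C)O1)C1=C2[C@H](c2ccccc2)CC(=O)O1 | intermediate
28 | (3S)-3-[(2R,3S,6R)-6-[(2E)-but-2-en-1-yl]-6-{(2S)-2-[(4S)-2,2-dimethyl-1,3-dioxolan-4-yl]-5-methylhex-5-en-1-yl}-4-hydroxy-2,3-dimethyl-5,7-dioxo-3,5,6,7-tetrahydro-2H-chromen-8-yl]-3-phenylpropanoic acid | C=C(C)CC[C@H]([C@H]3COC(C)(C)O3)C[C@@]1(C/C=C/C)C(=O)C2=C(O)[C@@H](C)[C@@H](C)OC2=C([C@@H](CC(=O)O)c2ccccc2)C1=O | intermediate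
29 | (3S)-3-[(2R,3S,6R)-6-{(2S)-2-[(4S)-2,2-dimethyl-1,3-dioxolan-4-yl]-5-methylhex-5-en-1-yl}-4-hydroxy-2,3-dimethyl-6-(3-methylbut-2-en-1-yl)-5,7-dioxo-3,5,6,7-tetrahydro-2H-chromen-8-yl]-3-phenylpropanoic acid | C=C(C)CC[C@H]([C@H]3COC(C)(C)O3)C[C@@]1(CC=C(C)C)C(=O)C2=C(O)[C@@H](C)[C@@H](C)OC2=C([C@@H](CC(=O)O)c2ccccc2)C1=O | intermediate
30 | (3S)-3-[(2R,3S,6R)-6-[(2S)-2-formyl-5-methylhex-5-en-1-yl]-4-hydroxy-2,3-dimethyl-6-(3-methylbut-2-en-1-yl)-5,7-dioxo-3,5,6,7-tetrahydro-2H-chromen-8-yl]-3-phenylpropanoic acid | C=C(C)CC[C@H](C=O)C[C@@]1(CC=C(C)C)C(=O)C2=C(O)[C@@H](C)[C@@H](C)OC2=C([C@@H](CC(=O)O)c2ccccc2)C1=O | intermediate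
31 | (3S)-3-[(2R,3S,6S)-4-hydroxy-2,3-dimethyl-6-(3-methylbut-2-en-1-yl)-6-[(2S)-5-methyl-2-(2-methylprop-1-en-1-yl)hex-5-en-1-yl]-5,7-dioxo-3,5,6,7-tetrahydro-2H-chromen-8-yl]-3-phenylpropanoic acid (CNP0155375.1) | C=C(C)CC[C@H](C=C(C)C)C[C@@]1(CC=C(C)C)C(=O)C2=C(O)[C@@H](C)[C@@H](C)OC2=C([C@@H](CC(=O)O)c2ccccc2)C1=O | target

## Step count and risks

Total steps: 21. Longest linear sequence: 15 (steps 1–3, 5–10, 15, 17–21).

Three steps most likely to fail:

Step 8. The alkene sits next to a diarylmethine carbon, so metathesis may be slow and ruthenium hydride could migrate the double bond into conjugation and destroy the benzylic centre. The fallback sets out from 12 and comes back at 15. The propenyl group is cleaved instead (OsO4 cat., NaIO4, 2,6-lutidine, dioxane–H2O), and the aldehyde is caught by the 7-OH as the five-ring lactol (2R,3S,9S)-5,8-dihydroxy-6-iodo-2,3-dimethyl-9-phenyl-2,3,8,9-tetrahydro-4H-furo[2,3-h]chromen-4-one F1. One-carbon Wittig homologation with Ph3P=CHOMe (MeOCH2PPh3Cl, KOt-Bu, THF, 0 °C) gives the enol ether (2R,3S)-5,7-dihydroxy-6-iodo-8-[(1S)-3-methoxy-1-phenylprop-2-en-1-yl]-2,3-dimethylchroman-4-one F2, and THF–1 M HCl hydrolyses it to lactol 15.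

Step 17. The 5-OH is chelated to the ketone and flanked by two ortho substituents, so the π-allyl etherification may stall. The fallback sets out from 24 and comes back at 26. It is a Mitsunobu etherification at high concentration under sonication (PPh3, DIAD, THF, 3 M) with the enantiomeric alcohol (2S)-but-3-en-2-ol F3, which reacts with inversion and so gives the same (R)-ether 26.

Step 18. The dienone formed from the lactone-capped arene cannot enolise, so the [3,3] equilibrium may stay on the ether side or drain away through Cope shifts. The fallback sets out from 26 and comes back at 28. The lactone is opened before the rearrangement (LiOH, THF–H2O, 0 °C) to the 7-hydroxy acid (3S)-3-[(2R,3S)-5-{[(2R)-but-3-en-2-yl]oxy}-6-{(2S)-2-[(4S)-2,2-dimethyl-1,3-dioxolan-4-yl]-5-methylhex-5-en-1-yl}-7-hydroxy-2,3-dimethyl-4-oxochroman-8-yl]-3-phenylpropanoic acid F4. Its disodium salt is heated (DMF–H2O, 90 °C), where the Claisen dienone tautomerises at once to the trione enolate, and acidification to pH 4 gives 28.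

## Further compounds

F1 | step 8 | (2R,3S,9S)-5,8-dihydroxy-6-iodo-2,3-dimethyl-9-phenyl-2,3,8,9-tetrahydro-4H-furo[2,3-h]chromen-4-one | C[C@H]1Oc2c3c(OC(O)[C@H]3c3ccccc3)c(I)c(O)c2C(=O)[C@H]1C
F2 | step 8 | (2R,3S)-5,7-dihydroxy-6-iodo-8-[(1S)-3-methoxy-1-phenylprop-2-en-1-yl]-2,3-dimethylchroman-4-one | C[C@H]1Oc2c([C@@H](C=COC)c3ccccc3)c(O)c(I)c(O)c2C(=O)[C@H]1C
F3 | step 17 | (2S)-but-3-en-2-ol | C[C@H](O)C=C
F4 | step 18 | (3S)-3-[(2R,3S)-5-{[(2R)-but-3-en-2-yl]oxy}-6-{(2S)-2-[(4S)-2,2-dimethyl-1,3-dioxolan-4-yl]-5-methylhex-5-en-1-yl}-7-hydroxy-2,3-dimethyl-4-oxochroman-8-yl]-3-phenylpropanoic acid | C[C@H]1Oc2c([C@@H](CC(=O)O)c3ccccc3)c(O)c(C[C@H](CCC(C)=C)[C@H]3COC(C)(C)O3)c(O[C@H](C)C=C)c2C(=O)[C@H]1C
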